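A straight run of readings invites you to extend it with a ruler, but the ruler assumes that the solid feeding the curve lasts, and that is the trap in this flask, where solid substrate dissolves while target forms.

| flask | solid substrate | first nucleophile | second nucleophile | remark | time |
|---|---|---|---|---|---|
| blue | 0.050 M | 0.25 M | 0.037 M | run made earlier |  |
| ochre | 0.050 M | 0.25 M | 0.15 M | run made earlier |  |
| flask | 0.050 M | 0.250 M | 0.0750 M |  | 25 min |

- blue (time / min: target / %): 3.00: 1.0; 6.00: 3.1; 8.00: 4.0; 12.0: 6.1; 15.0: 8.0; 20.0: 9.5
- ochre (time / min: target / %): 1.50: 0.9; 2.50: 1.1; 4.00: 1.7; 6.00: 2.5; 8.00: 3.5; 12.0: 5.9; 20.0: 9.3

(standard deviation of a reading: 0.3 percentage points)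

- given per volume of solution although it is solid: solid substrate
- at the start none of the solid substrate is in solution

* how much target there is at 25 min, in percent of the solid substrate charged
* the change that raises the amount of target at 25 min, in percent of the solid substrate charged most ("none" if none brings more than 2 percentage points) (west / south-east / north-west / east / none)
* amount of target at 25 min, in percent of the solid substrate charged, after west

- west: doubling the solubility of the solid substrate, all else as stated
- south-east: doubling the amount of first nucleophile, all else as stated
- north-west: doubling the amount of second nucleophile, all else as stated
- east: doubling the dissolution coefficient of the solid substrate, all else as stated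

Replace each curve by its mean: the two runs stand at 9.5 % and 9.3 % after 20.0 min, which gives 0.00470 min⁻¹ as a fraction of the charge, and this mean slope, the apparent zero-order rate, carried to 25 min gives 11.7 %. To check that replacement, split the curves at 12.0 min: the slope reads 0.00500 min⁻¹ before and 0.00425 min⁻¹ after, lower, though with a scatter of 0.3 percentage points per reading that is a lean and no proof, and it brings my own figure down to 11.5 %.

Now turn the settings one by one. Second nucleophile rises by a factor of 4.05 between the runs while the last readings differ by 0.2 points, so I expect no gain from north-west. I read the later slope, lower than the earlier one, as a supply no longer holding its level, so I expect little from west or east, which speed the supply. First nucleophile stands at 0.25 M in both runs, so they do not show its effect; if target is a share taken in proportion to it, south-east carries my figure to about 23.0 %, and that is my choice.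

The forecast, from which I part on the choice, says 11.7 % (10.8 % to 12.6 %) and west with 23 % (19.5 % to 25 %), holding that "Solubility raises the rate in either case".

The flask gives 10.4 %, and the best change is south-east, worth 8.2 points, while west brings 0.5 points and ends at 10.9 %, east 0.21 points and north-west −0.6 points.

    second nucleophile + intermediate → other capture product (k = 8.61 L mol⁻¹ s⁻¹)
    intermediate → solvolysis product (k = 8.52 s⁻¹)
    first nucleophile + intermediate → target (k = 5.13 L mol⁻¹ s⁻¹)
    starting material → intermediate (k = 0.00160 s⁻¹)
    solid substrate ⇌ starting material, rate k5*(cs5 - [starting material]) while solid is left; crystals form when [starting material] > cs5 (solubility = 29.0 mM, k = 0.00988 s⁻¹)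

In the flask, solid substrate stands at 0 % by 12.5 min, and at 25.0 min solvolysis product holds 70.1 % against 10.4 % of target. Take the neighbouring flask with 0.10 M of first nucleophile, 2.00 equiv to the solid substrate: the mean slope, scaled by the ratio of first nucleophile and carried to 25 min, gives 4.70 %, and that flask gives 4.50 %.

The readings were generated by integration for an exercise; noise was put on by code.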